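The numbers in the tables come from a simulation for an exercise; the scatter is artificial.

The decision is when to stop the flask, and one ratio answers it.

common to all: Z 0.82 mol%
- ash: D 1 M; J 2 M; run made earlier
- flask: D 2.0 M; J 2.00 M; time 15 d

ash run (percent of the D charged)

| time / h | E / % | Q / % |
|---|---|---|
| 6.00 | 79 | 7 |
| 12.0 | 79 | 13 |
| 20.0 | 69 | 21 |
| 25.0 | 64 | 25 |
| 30.0 | 60 | 29 |
| 40.0 | 51 | 38 |

(each reading ± 1.5 percentage points)

- time, not beyond 15 d, at which the flask holds most E
- the amount of E, in percent of the D charged, at that time
- the first time at which E reaches 23%, in the same percent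

- the earlier runs were read with a standard deviation of 1.5 percentage points
- steps that have been proposed: Z + E -> Z + Q; D + J -> L; D -> E; Z -> X
- no earlier run changes the charge of Z; that part of a forecast is a guess

The ash run looks contradictory: E falls from 69% to 51% between 20.0 h and 40.0 h, which reads as a loss constant of 0.0151 h⁻¹ and a half-life of 45.9 h, yet E never reads above 79% while E and Q together level at 89.0%.

The gap clears up once the feed of E is counted. E and Q together read 86.0% after 6.00 h, and against that level this gives D a loss constant of 0.565 h⁻¹, a rough reading. The flask has the same 2.00 M of J, so it takes over this constant and the level, and the same loading at twice the molarity of Z, so, guessing that the pseudo-first-order loss of E follows Z, E loses 0.0302 h⁻¹ there. Divided, these give 18.7, the filling ratio: the loss constant of D over that of E in the same flask.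

For two first-order steps in series, the shortfall of the top below the level, in decades, is the common logarithm of this ratio, 1.27, over the ratio minus one. That is 0.0719, a factor of 0.847, so this reckoning puts the top of the flask at 75.4% after 0.228 d, and, with the loss of E on the way up neglected, E at 23% after 0.529 h. In the ash run the ratio is 37.4, and the same rule puts the top near 80.6%, beside the 79% read there.

The forecast, which calls the order in Z “a guess”, gives 0.25 d, 75% and 0.58 h, with its times later than this reckoning's.

| | reckoned | flask |
|---|---|---|
| time of most E | 0.228 d | 0.246 d |
| most E | 75.4% | 75.1% |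
| E reaches 23% | 0.529 h | 0.588 h |

    Z + E → Z + Q (k = 0.0323 M⁻¹ min⁻¹)
    D + J → L (k = 4.42 × 10⁻⁴ M⁻¹ min⁻¹)
    D → E (k = 0.00762 min⁻¹)
    Z → X (k = 1.14 × 10⁻⁴ min⁻¹)

In the flask, D has a half-life of 0.063 d by its turning into E alone, and E one of 0.91 d by Z + E alone with Z as charged, 14.4 times longer. At the top, the filling ratio asks for E at about 16.6 times D, and the flask holds 75.1% of E beside 5.01% of D at 0.246 d.

In a neighbouring flask, the same but with 0.49 mol% of Z, the ratio becomes 31.3, the shortfall 0.0494 decade, and the reckoned top 79.4%; the computed top there is 79.5%.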